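## Structural features

The target is a drimane: a trans-fused decalin (rings A and B) with a gem-dimethyl group at C4, an angular methyl at C10 and a methyl carbinol at C8. Through the exocyclic trisubstituted alkene C11=C1', C9 carries a five-membered carbocycle. Four contiguous stereocentres lie on the decalin (C5, C10, C9, C8). C8 has its hydroxyl axial (8β) and its methyl equatorial, so it is the C8 epimer of the sclareolide pattern, and it stands next to C9, whose side chain is equatorial. The side ring is an enolised cyclopentane-1,3-dione: C2'–OH and C4'=O flank C3'–H, C1' is the alkylidene carbon and C5' is a CHCl stereocentre. C9 is cis to the oxygenated C2' and trans to C5', the arrangement that a condensation of a C11 aldehyde with a cyclopentanedione would not favour. C5' (R) is the only stereocentre outside the decalin; it is five bonds from C9 and on the far side of the alkene, so the decalin cannot be expected to control it. Its hydrogen is acidic (α to C4'=O, allylic, α to chlorine) and can be lost by enolisation or by tautomerism to an endocyclic ene-dione. Other fragile points are the tertiary axial alcohol (elimination, retro-aldol at the aldehyde stage, closure onto C2') and the vinylogous acid. The decalin can be bought; the real difficulty is the side ring with a defined C11=C1' geometry and a defined C5'. The key step uses the 1,3-relationship of the C2' and C4' oxygens: C2'–C3' is the bond that an ester-type carbonyl on C1' and a methyl ketone (C3' its methyl) make in a Claisen condensation, with C11=C1' already in place.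

## Logic of the disconnections

**23 ⇒ 20.** Cut C5'–Cl. C5' is the one labile stereocentre, so it is made last. Its synthon is a C4'–C5' enol plus electrophilic chlorine. Silylating both dione oxygens (21) avoids having to tell O2' from O4', which an O-alkylation of the vinylogous acid could not be trusted to do (the unhindered O4' would react first). The gain is that all earlier chemistry is free of the epimerisable chloride. The demands are attack at C5' and not C3', face selection by an external chiral agent, and no base after the C–Cl bond exists.

**20 ⇒ 18 (key).** Cut C2'–C3' and, in the retro sense, rejoin O8 to C2'. The acrylate of the key step is carried as its lactone with the C8 oxygen and not as an acyclic methyl ester with O8 silylated (the keto analogue of 16). Three reasons: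
- The lactone holds C11=C1' in a six-membered ring, so the geometry cannot drift at the precursor stage.
- A cisoid lactone carbonyl is a much better acyl donor for a closure that is stereoelectronically demanding.
- The leaving group is the C8 alkoxide itself, so 20 emerges with its hydroxyl free and no deprotection is needed once the chloride is present.

The gain is one ring and no stereocentre to control. The demand is that the C3' enolate must close although the allylic C5' methylene is the more acidic site; a claim of clean kinetic methyl-enolate formation is not relied on.

**18 ⇒ 17.** Change C4'=O to a terminal alkene. The acetonyl group is carried as an allyl group, which tolerates cross-coupling and fluoride. The demand is Markovnikov oxidation of the monosubstituted alkene without moving either double bond.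

**17 ⇒ 14 + 15 (through 16).** Cut C1'–C5' and open O8–C2'. C1' is a vinyl-metal carbon, so C3'–C5' arrive as one three-carbon electrophile. Coupling with retention places C5' trans to C9, and lactonisation is possible only because C9 is cis to the ester. The demand is transmetalation from a hindered, electron-poor stannane.

**14 ⇒ 12 + 13.** Cut C1'–Sn and C11–H. A syn addition across an alkyne turns the geometry problem into a regiochemistry problem: tin must go to C1'.

**12 ⇒ 9 + 10 (through 11); 9 ⇒ 7 + 8.** Cut C1'–C2' and C11=C1'. The side chain is reduced to an aldehyde plus two one-carbon reagents. The demand is a non-basic olefination of a hindered aldehyde with a β-silyloxy group, with C9 untouched.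

**7 ⇒ 6 ⇒ 5 ⇒ 4 ⇒ 2 (through 3).** Protect O8, then excise C12: glycol cleavage of C11–C12 after reduction, preceded by oxygenation of C11. This reaches a C16 lactone that already has C5, C8, C9 and C10 correct. The demand is enolate oxidation at C11 and mild handling of a β-hydroxy aldehyde.

**2 ⇒ 1.** Invert C8 by heterolysis and reclosure of the C8–O bond. The demand is acid that ionises only this tertiary C–O bond.

## Other disconnections considered

**Alternative 1:** The cut is C5–C10 and C8–C9, so both decalin rings. Forward, the trienal A1 would undergo an intramolecular Diels–Alder reaction under a chiral oxazaborolidinium Lewis acid to give A2.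
- In its favour: both rings and four stereocentres would form in one step from an achiral chain; the relative configuration follows from an endo transition state of an (E)-enal and an (E,E)-diene; C11 is already an aldehyde and the C8 oxygen is already β.
- Against it here: the dienophile carbon C10 is fully substituted and the diene terminus C5 adjoins the quaternary C4, a congested case for this catalyst class. A cycloadduct of a 1-acetoxydiene carries hydrogen, not methyl, at C8, so A2 is a 12-nordrimane. Hydrogenation, acetate cleavage, oxidation and methyl addition (with the aldehyde masked and a β-acetoxy aldehyde prone to elimination) would still be needed before the level of 7.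
- Comparison: on structure it builds what the chosen plan buys and leaves the side ring untouched. On mechanism it is the equal of any step of the chosen plan in stereochemical clarity, and it is the better plan in not depending on a natural lactone (either enantiomer, ring A analogues). On step economy it is clearly longer.

**Alternative 2:** The cut is C7–C8. Forward, SmI2 would reduce the iodide of A3 and the organosamarium would add to the samarium-chelated ketone, closing ring B to A4.
- In its favour: the C8 carbinol would be set kinetically with the hydroxyl cis to the C9 ester under neutral conditions, and C11 arrives as an ester so no carbon has to be excised.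
- Against it here: A3 needs an enantiopure cyclohexane with the quaternary C10 bonded to an acetoacetate α-carbon, a neopentyl bond that simple alkylation cannot make, so many steps precede the key step. A4 must still be reduced to 6.
- Comparison: on structure it again addresses ring B, which is not the difficulty. On mechanism, the chelation-controlled addition is the better way to set C8 than the thermodynamic acid epimerisation of step 1. On step economy it is well behind.

**Alternative 3:** The cut is C4–C5 and C9–C10. Forward, a BINOL-derived proton source with SnCl4 would protonate the terminal alkene of A5 and the cation cascade would end on the keto ester enol to give A6.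
- In its favour: A5 is one alkylation away from bulk chemicals, so A6 would be two steps from commerce. A methyl nucleophile should add to the C8 ketone of A6 equatorially, away from the axial C10 methyl, giving the required 8β-hydroxyl and A4.
- Against it here: absolute stereocontrol with a keto ester terminator is less secure than a chiral-pool lactone; partial cyclisation and O-termination can compete; the methyl addition must beat enolisation of a β-keto ester.
- Comparison: on structure it is the shortest way to the decalin. On mechanism the chair–chair folding gives reliable relative configuration, but enantiomeric purity would be below that of 1. On step economy it is the equal of, or slightly better than, steps 1 to 4 of the chosen plan (about three steps to A4), and it needs no natural feedstock. It would still need a reduction to 6 and the whole side-ring sequence.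

Key step: step 11

Assumption: the decalin uses drimane locants (C11 on C9, C12 the C8 methyl) and the side ring uses primed locants (C1' alkylidene, C2' and C4' oxygenated, C3' between them, C5' chlorinated).
Assumption: 20 and 23 are drawn as the C2' enol; the C4' enol is the same compound in tautomeric equilibrium.
Assumption: 4 is carried as whichever C11 epimer or mixture forms, since C11 becomes trigonal in step 4.

## Route

**Step 1**
Reactants: 1 (+)-sclareolide
Product: 2 8-epi-sclareolide
Conditions: conc. H2SO4, HCO2H, 50 °C
Reagents that add atoms: none
Why: Acid-mediated alkyl–oxygen heterolysis of the tertiary C8–O bond and reclosure of the acid onto the C8 cation from the β face should give the cis-fused γ-lactone, the thermodynamically preferred ring fusion (known lactone epimerisation); this sets 8β-O/8α-CH3 and leaves C5, C9 and C10 untouched.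

**Step 2**
Reactants: 2 8-epi-sclareolide
Product: 4 11-hydroxy-8-epi-sclareolide, via potassium lactone enolate 3 (not isolated)
Conditions: KN(SiMe3)2, THF, −78 °C; then 2-(phenylsulfonyl)-3-phenyloxaziridine, −78 °C; aq. NH4Cl
Reagents that add atoms: 2-(phenylsulfonyl)-3-phenyloxaziridine, O=S(=O)(N1OC1c1ccccc1)c1ccccc1
Why: Enolate oxidation (α-hydroxylation of a lactone enolate by an N-sulfonyloxaziridine); the new C11 carbinol configuration is immaterial because C11 becomes the aldehyde carbon in step 4.

**Step 3**
Reactants: 4 11-hydroxy-8-epi-sclareolide
Product: 5 8β-hydroxy-9β-(1,2-dihydroxyethyl)-11-nordrimane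
Conditions: LiAlH4, THF, 0 → 23 °C; H2O quench
Reagents that add atoms: none
Why: Hydride reduction of the lactone to the primary alcohol gives the C11–C12 diol beside the tertiary C8 alcohol; no stereocentre of the decalin is affected.

**Step 4**
Reactants: 5 8β-hydroxy-9β-(1,2-dihydroxyethyl)-11-nordrimane
Product: 6 8β-hydroxydriman-11-al
Conditions: NaIO4, THF–H2O (pH 7 buffer), 0 °C
Reagents that add atoms: none
Why: Periodate glycol cleavage removes C12 as formaldehyde and leaves C11 as the aldehyde; the tertiary 8-OH has no vicinal partner, and the neutral, cold conditions should avoid retro-aldol opening of the β-hydroxy aldehyde and keep the equatorial C9 formyl group.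

**Step 5**
Reactants: 6 8β-hydroxydriman-11-al
Product: 7 8β-(triethylsilyloxy)driman-11-al
Conditions: Et3SiOTf, 2,6-lutidine, CH2Cl2, −78 → 0 °C
Reagents that add atoms: triethylsilyl triflate, CC[Si](CC)(CC)OS(=O)(=O)C(F)(F)F
Why: Silyl triflate with a hindered pyridine silylates the axial tertiary alcohol at low temperature; the ether blocks retro-aldol cleavage and alkoxide chemistry in steps 6 to 8.

**Step 6**
Reactants: 7 8β-(triethylsilyloxy)driman-11-al; 8 carbon tetrabromide
Product: 9 11-(dibromomethylidene)-8β-(triethylsilyloxy)drimane
Conditions: CBr4, PPh3, Zn, CH2Cl2, 23 °C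
Reagents that add atoms: carbon tetrabromide (8), BrC(Br)(Br)Br
Why: Dibromo-olefination (first stage of the Corey–Fuchs sequence) with a non-basic phosphorus ylide, so neither C9 nor the β-silyloxy group is endangered; zinc consumes Ph3PBr2, which could otherwise attack the silyl ether.

**Step 7**
Reactants: 9 11-(dibromomethylidene)-8β-(triethylsilyloxy)drimane; 10 methyl chloroformate
Product: 12 methyl 3-[8β-(triethylsilyloxy)-11-nordriman-9β-yl]prop-2-ynoate, via lithium acetylide 11 (not isolated)
Conditions: n-BuLi (2.1 equiv), THF, −78 °C; then ClCO2Me, −78 → 0 °C
Reagents that add atoms: methyl chloroformate (10), COC(Cl)=O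
Why: Second stage of the Corey–Fuchs sequence: bromine–lithium exchange and Fritsch–Buttenberg–Wiechell rearrangement give the acetylide, which is C-acylated by the chloroformate faster than the product ester can react further.

**Step 8**
Reactants: 12 methyl 3-[8β-(triethylsilyloxy)-11-nordriman-9β-yl]prop-2-ynoate; 13 tributyltin hydride
Product: 14 methyl (E)-3-[8β-(triethylsilyloxy)-11-nordriman-9β-yl]-2-(tributylstannyl)prop-2-enoate
Conditions: Pd(PPh3)4 (cat.), n-Bu3SnH (slow addition), THF, 0 → 23 °C
Reagents that add atoms: tributyltin hydride (13), CCCC[SnH](CCCC)CCCC
Why: Syn-hydrostannation of an alkynoate catalysed by zerovalent palladium puts H on C11 and tin on C1' from the same side, so C9 ends cis to the ester; the bulk at C9 reinforces the electronic preference for α-stannylation.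

**Step 9**
Reactants: 14 methyl (E)-3-[8β-(triethylsilyloxy)-11-nordriman-9β-yl]-2-(tributylstannyl)prop-2-enoate; 15 allyl bromide
Product: 17 allyl lactone (O8–C2' δ-lactone of (Z)-2-allyl-3-(8β-hydroxy-11-nordriman-9β-yl)prop-2-enoic acid), via silyl ether allyl ester 16 (not isolated)
Conditions: allyl bromide, Pd2(dba)3 (cat.), AsPh3, CuI, DMF, 40 °C; then n-Bu4NF, THF, 23 °C; aq. NH4Cl
Reagents that add atoms: allyl bromide (15), C=CCBr
Why: Stille allylation with copper co-catalysis proceeds with retention at C1', so the allyl group (C5', C4', C3') ends trans to C9. Fluoride then cleaves the tertiary silyl ether, and the C8 alkoxide, held cis to the ester, lactonises by transesterification. The same fluoride removes tin as Bu3SnF.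

**Step 10**
Reactants: 17 allyl lactone
Product: 18 keto lactone (O8–C2' δ-lactone of (Z)-3-(8β-hydroxy-11-nordriman-9β-yl)-2-(2-oxopropyl)prop-2-enoic acid)
Conditions: PdCl2 (cat.), CuCl, O2 (1 atm), DMF–H2O, 23 °C
Reagents that add atoms: water, O
Why: Wacker oxidation (Markovnikov oxypalladation of the monosubstituted alkene) gives the methyl ketone; the conjugated, trisubstituted lactone alkene is electron-poor and hindered and should not react.

**Step 11**
Reactants: 18 keto lactone
Product: 20 (4Z)-3-hydroxy-4-[(8β-hydroxy-11-nordriman-9β-yl)methylidene]cyclopent-2-en-1-one, via lithium methyl-ketone enolate 19 (not isolated)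
Conditions: LiN(SiMe3)2 (2.5 equiv), THF (0.02 M, inverse addition), −78 → −20 °C; aq. HCl to pH 3, 0 °C
Reagents that add atoms: none
Why: LiN(SiMe3)2 removes a C3' proton of the methyl ketone; enolate 19 adds to the lactone carbonyl C2', the tetrahedral intermediate collapses by expelling the C8 alkoxide, and that alkoxide (or excess amide) deprotonates C3' of the new 1,3-dione, so the product rests as a vinylogous carboxylate until the acidic work-up. The closest known reaction types are the base-mediated intramolecular Claisen condensation of 4-oxoalkanoate esters to cyclopentane-1,3-diones and the C-acylation of ketone enolates by δ-lactones. The five-membered ring closes in the 5-(enolendo)-exo-trig mode, the less favourable enolate mode, which is the reason for using a cisoid lactone carbonyl as acyl donor instead of an acyclic methyl ester. No stereocentre is formed. The selectivity needed is C3' over the more acidic, allylic C5' methylene: the C5' dienolate cannot close a ring, cannot change the C11=C1' geometry because that alkene is endocyclic in the lactone, and is fed back through proton exchange with HN(SiMe3)2, while ring closure is made irreversible by formation of the dione enolate. An amide of this strength should not deprotonate that enolate at C5', so the exocyclic alkene should stay in place, and protonation at low temperature should return 20 as the C2' enol with C9 cis to C2'.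

**Step 12**
Reactants: 20 (4Z)-3-hydroxy-4-[(8β-hydroxy-11-nordriman-9β-yl)methylidene]cyclopent-2-en-1-one
Product: 23 (4E,5R)-5-chloro-3-hydroxy-4-[(8β-hydroxy-11-nordriman-9β-yl)methylidene]cyclopent-2-en-1-one, via tris(trimethylsilyl) dienol ether 21 (not isolated), via silylated chloro ketone 22 (not isolated)
Conditions: Me3SiOTf, Et3N, CH2Cl2, −78 → 0 °C; pentane, filter; then NCS, chiral squaramide hydrogen-bond donor (tert-leucine 2-arylpyrrolidine amide type, 10 mol %), t-BuOMe, −60 °C; then 0.5 M aq. HCl, THF, 0 °C
Reagents that add atoms: N-chlorosuccinimide, O=C1CCC(=O)N1Cl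
Why: Proposed new method: soft enolisation with Me3SiOTf/Et3N should silylate O8 and both dione oxygens and give 21, a cross-conjugated 1,3-bis(silyloxy)diene whose terminal carbon C5' is the most nucleophilic site, because attack there leaves a bis(silyloxy)allyl cation whereas attack at C3' or C11 does not. NCS bound to the chiral hydrogen-bond donor then transfers chlorine to one face of C5', and dilute acid removes all three silyl groups. The closest known reaction types are the terminal halogenation of 1,3-bis(silyloxy)-1,3-dienes by N-halosuccinimides and the squaramide-catalysed enantioselective chlorination of silyl ketene acetals with NCS. The decalin is too remote to bias C5', so the (5'R) configuration rests on the catalyst, whose enantiomer has to be chosen by trial. No base is present once the C–Cl bond exists, so the acidic C5'–H should not epimerise.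

## Compound list

1 | (+)-sclareolide (trans-fused γ-lactone; 8α-O, 8β-CH3, 9αH, 5αH, 10β-CH3) | CC1(C)CCC[C@]2(C)[C@H]3CC(=O)O[C@]3(C)CC[C@@H]12 | starting material
2 | 8-epi-sclareolide (cis-fused γ-lactone; 8β-O, 8α-CH3, other centres as in 1) | CC1(C)CCC[C@]2(C)[C@H]3CC(=O)O[C@@]3(C)CC[C@@H]12 | intermediate
3 | potassium enolate of 2 (C11=C12–OK) | CC1(C)CCC[C@]2(C)[C@H]3C=C(O[K])O[C@@]3(C)CC[C@@H]12 | intermediate
4 | 11-hydroxy-8-epi-sclareolide (C11 not assigned) | CC1(C)CCC[C@]2(C)[C@H]3C(O)C(=O)O[C@@]3(C)CC[C@@H]12 | intermediate
5 | 8β-hydroxy-9β-(1,2-dihydroxyethyl)-11-nordrimane (C11 carbinol not assigned) | CC1(C)CCC[C@]2(C)[C@@H](C(O)CO)[C@@](C)(O)CC[C@@H]12 | intermediate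
6 | 8β-hydroxydriman-11-al (8α-CH3, 9β-CHO, 5αH, 10β-CH3) | CC1(C)CCC[C@]2(C)[C@@H](C=O)[C@@](C)(O)CC[C@@H]12 | intermediate
7 | 8β-(triethylsilyloxy)driman-11-al | CC1(C)CCC[C@]2(C)[C@@H](C=O)[C@@](C)(O[Si](CC)(CC)CC)CC[C@@H]12 | intermediate
8 | carbon tetrabromide | BrC(Br)(Br)Br | starting material
9 | 11-(dibromomethylidene)-8β-(triethylsilyloxy)drimane (C9–CH=CBr2) | CC1(C)CCC[C@]2(C)[C@@H](C=C(Br)Br)[C@@](C)(O[Si](CC)(CC)CC)CC[C@@H]12 | intermediate
10 | methyl chloroformate | COC(Cl)=O | starting material
11 | lithium acetylide C9–C11≡C1'–Li of the 8β-(triethylsilyloxy)drimane | CC1(C)CCC[C@]2(C)[C@@H](C#C[Li])[C@@](C)(O[Si](CC)(CC)CC)CC[C@@H]12 | intermediate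
12 | methyl 3-[8β-(triethylsilyloxy)-11-nordriman-9β-yl]prop-2-ynoate | CC1(C)CCC[C@]2(C)[C@@H](C#CC(=O)OC)[C@@](C)(O[Si](CC)(CC)CC)CC[C@@H]12 | intermediate
13 | tributyltin hydride | CCCC[SnH](CCCC)CCCC | starting material
14 | methyl (E)-3-[8β-(triethylsilyloxy)-11-nordriman-9β-yl]-2-(tributylstannyl)prop-2-enoate (H11 and Sn cis; C9 cis to CO2Me) | CC1(C)CCC[C@]2(C)[C@@H](/C=C(\C(=O)OC)[Sn](CCCC)(CCCC)CCCC)[C@@](C)(O[Si](CC)(CC)CC)CC[C@@H]12 | intermediate
15 | allyl bromide | C=CCBr | starting material
16 | methyl (Z)-2-allyl-3-[8β-(triethylsilyloxy)-11-nordriman-9β-yl]prop-2-enoate (C9 cis to CO2Me) | CC1(C)CCC[C@]2(C)[C@@H](/C=C(\C(=O)OC)CC=C)[C@@](C)(O[Si](CC)(CC)CC)CC[C@@H]12 | intermediate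
17 | allyl lactone: O8–C2' δ-lactone of (Z)-2-allyl-3-(8β-hydroxy-11-nordriman-9β-yl)prop-2-enoic acid (cis-fused 5,6-dihydro-2H-pyran-2-one) | CC1(C)CCC[C@]2(C)[C@H]3C=C(CC=C)C(=O)O[C@@]3(C)CC[C@@H]12 | intermediate
18 | keto lactone: O8–C2' δ-lactone of (Z)-3-(8β-hydroxy-11-nordriman-9β-yl)-2-(2-oxopropyl)prop-2-enoic acid | CC1(C)CCC[C@]2(C)[C@H]3C=C(CC(C)=O)C(=O)O[C@@]3(C)CC[C@@H]12 | intermediate
19 | C3' lithium enolate of 18 (C4'(OLi)=C3'H2) | CC1(C)CCC[C@]2(C)[C@H]3C=C(CC(=C)O[Li])C(=O)O[C@@]3(C)CC[C@@H]12 | intermediate
20 | (4Z)-3-hydroxy-4-[(8β-hydroxy-11-nordriman-9β-yl)methylidene]cyclopent-2-en-1-one (des-chloro target; C9 cis to C2') | CC1(C)CCC[C@]2(C)[C@@H](/C=C3\C(O)=CC(=O)C3)[C@@](C)(O)CC[C@@H]12 | intermediate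
21 | 8-O,2'-O,4'-O-tris(trimethylsilyl) dienol ether of 20 (C2'=C3' and C4'=C5'; C9 cis to C2') | CC1(C)CCC[C@]2(C)[C@@H](/C=C3\C(O[Si](C)(C)C)=CC(O[Si](C)(C)C)=C3)[C@@](C)(O[Si](C)(C)C)CC[C@@H]12 | intermediate
22 | (5'R)-5'-chloro-8-O,2'-O-bis(trimethylsilyl) derivative of 23 (C4' ketone) | CC1(C)CCC[C@]2(C)[C@@H](/C=C3\C(O[Si](C)(C)C)=CC(=O)[C@@H]3Cl)[C@@](C)(O[Si](C)(C)C)CC[C@@H]12 | intermediate
23 | (4E,5R)-5-chloro-3-hydroxy-4-[(8β-hydroxy-11-nordriman-9β-yl)methylidene]cyclopent-2-en-1-one, CNP0279879.2 (C9 cis to C2') | CC1(C)CCC[C@]2(C)[C@@H](/C=C3\C(O)=CC(=O)[C@@H]3Cl)[C@@](C)(O)CC[C@@H]12 | target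

## Step count and least certain steps

Total step count: 12. Longest linear sequence: 12 steps from 1 (the route is fully linear).

**Step 12 (chlorination).** The most likely failure is poor facial selectivity in the chlorine transfer: the dienol ether is flat at C5' and its nearest stereocentre is five bonds away, so everything depends on a catalyst not yet shown on this substrate class. Chlorination at C3' and acid-induced loss of silyl groups before the transfer are further risks. Fallback, setting out from 21 (made from 20 as in step 12) and returning at 23: uncatalysed chlorination of 21 with N-chlorosuccinimide, a known terminal halogenation of 1,3-bis(silyloxy)dienes, followed by the same acidic work-up, would give 23 together with its 5'-epimer F1; the two are diastereomers and would be separated by chromatography. F1 would be re-silylated (Me3SiOTf, Et3N) to the 5'-chloro tris(silyl) dienol ether F2, in which C5' is trigonal, and protonated at low temperature with dilute acid to return a mixture of 23 and F1 for another separation.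

**Step 11 (key step).** The most likely failure is unproductive enolisation at the doubly activated C5' methylene. If the dienolate accumulates, ring closure through the small share of C3' enolate may be slow, and on warming proton return at C11 would move the alkene out of the lactone ring into conjugation with the ketone; the 5-(enolendo) trajectory may also let intermolecular condensation compete. Fallback, setting out from 17 and returning at 20: hydroxybromination of the terminal alkene (N-bromosuccinimide, wet DMSO) would give bromohydrin F3, and oxidation with Dess–Martin periodinane would give bromomethyl ketone F4. SmI2 (divalent samarium) in THF at −78 °C would reduce the C–Br bond and give the C3' samarium enolate F5 regiospecifically, with no base in the flask; F5 would close onto the lactone in a Reformatsky-type acylation to give 20 after acidic work-up.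

**Step 10 (Wacker oxidation).** The most likely failure is migration of the terminal alkene along the skipped diene by palladium hydride before oxidation, or acid-promoted conjugation of the β,γ-unsaturated ketone after it; attack at the terminal carbon directed by the lactone carbonyl would give aldehyde. Fallback, setting out from 14 and returning at 18: Stille coupling of 14 with 2-methoxyallyl bromide under the conditions of step 9 would give the enol ether F6, which already carries the C4' oxygen. The fluoride stage would give the lactone enol ether F7, and brief treatment with aqueous oxalic acid would hydrolyse the enol ether to 18 without an oxidation.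

**Step 9 (Stille allylation and lactonisation).** The most likely failure is slow transmetalation from the hindered, electron-poor α-stannyl acrylate, so that protodestannylation and allyl homocoupling take over; in the fluoride stage, incomplete cleavage of the tertiary silyl ether or base-induced conjugation of the skipped diene may occur. Fallback, setting out from 14 and returning at 16 (then on to 17 by the fluoride stage): iododestannylation (I2, CH2Cl2, 0 °C) with retention would give the vinyl iodide F8, which would be coupled in the reverse sense with allyltributylstannane (Pd2(dba)3, AsPh3, DMF); oxidative addition of the iodide replaces the difficult transmetalation.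

## Further compounds

F1 | step 12 | (4E,5S)-5-chloro-3-hydroxy-4-[(8β-hydroxy-11-nordriman-9β-yl)methylidene]cyclopent-2-en-1-one (5'-epimer of 23) | CC1(C)CCC[C@]2(C)[C@@H](/C=C3\C(O)=CC(=O)[C@H]3Cl)[C@@](C)(O)CC[C@@H]12
F2 | step 12 | 5'-chloro-8-O,2'-O,4'-O-tris(trimethylsilyl) dienol ether (C2'=C3' and C4'=C5') | CC1(C)CCC[C@]2(C)[C@@H](/C=C3\C(O[Si](C)(C)C)=CC(O[Si](C)(C)C)=C3Cl)[C@@](C)(O[Si](C)(C)C)CC[C@@H]12
F3 | step 11 | bromohydrin of 17 (C4'–OH, C3'–Br; C4' not assigned) | CC1(C)CCC[C@]2(C)[C@H]3C=C(CC(O)CBr)C(=O)O[C@@]3(C)CC[C@@H]12
F4 | step 11 | bromomethyl ketone (3'-bromo derivative of 18) | CC1(C)CCC[C@]2(C)[C@H]3C=C(CC(=O)CBr)C(=O)O[C@@]3(C)CC[C@@H]12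
F5 | step 11 | C3' diiodosamarium enolate of 18 | CC1(C)CCC[C@]2(C)[C@H]3C=C(CC(=C)O[Sm](I)I)C(=O)O[C@@]3(C)CC[C@@H]12
F6 | step 10 | methyl (Z)-2-(2-methoxyallyl)-3-[8β-(triethylsilyloxy)-11-nordriman-9β-yl]prop-2-enoate | CC1(C)CCC[C@]2(C)[C@@H](/C=C(\C(=O)OC)CC(=C)OC)[C@@](C)(O[Si](CC)(CC)CC)CC[C@@H]12
F7 | step 10 | 2-methoxyallyl lactone (C4' methyl enol ether of 18) | CC1(C)CCC[C@]2(C)[C@H]3C=C(CC(=C)OC)C(=O)O[C@@]3(C)CC[C@@H]12
F8 | step 9 | methyl (E)-2-iodo-3-[8β-(triethylsilyloxy)-11-nordriman-9β-yl]prop-2-enoate (C9 cis to CO2Me) | CC1(C)CCC[C@]2(C)[C@@H](/C=C(\C(=O)OC)I)[C@@](C)(O[Si](CC)(CC)CC)CC[C@@H]12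
A1 | alternative 1 | (2E,8E,10E)-11-acetoxy-3,7,7-trimethylundeca-2,8,10-trienal | O=C/C=C(\C)CCCC(C)(C)/C=C/C=C/OC(C)=O
A2 | alternative 1 | 8β-acetoxy-12-nordrim-6-en-11-al | CC1(C)CCC[C@]2(C)[C@@H](C=O)[C@@H](OC(C)=O)C=C[C@@H]12
A3 | alternative 2 | methyl 2-[2-(2-iodoethyl)-1,3,3-trimethylcyclohexyl]-3-oxobutanoate (ring centres as C5 and C10 of the drimane; acetoacetate carbon not assigned) | CC1(C)CCC[C@](C)(C(C(C)=O)C(=O)OC)[C@H]1CCI
A4 | alternative 2 | methyl 8β-hydroxydriman-11-oate | CC1(C)CCC[C@]2(C)[C@@H](C(=O)OC)[C@@](C)(O)CC[C@@H]12
A5 | alternative 3 | methyl (6E)-7,11-dimethyl-3-oxododeca-6,10-dienoate | COC(=O)CC(=O)CC/C=C(\C)CCC=C(C)C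
A6 | alternative 3 | methyl 8-oxo-12-nordriman-11-oate | CC1(C)CCC[C@]2(C)[C@@H](C(=O)OC)C(=O)CC[C@@H]12
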